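**Retrosynthetic overview**

- The strategy rests on ring B, a benzene ring with OH on C3' and C5' and the heptamethylene chain on C1', all three mutually meta. C1', C2', C6' and the hydroxyl carbon C5' come from a 3-alkylcyclobutenone; C3' (ethoxy-bearing) and C4' come from ethoxyacetylene (Danheiser benzannulation on the intact ester).
- Target ⇒ (BBr3 dealkylation) ring A dimethyl ether / ring B monoethyl ether ⇒ (benzannulation, ring B) cyclobutenone ester + HC≡COEt ⇒ (dichloroketene [2+2], then Zn) terminal-alkyne ester.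
- Alkyne ester ⇒ (Mitsunobu, inversion at C4) (S)-tridec-12-yn-4-ol + 2,4-dimethoxy-6-undecylbenzoic acid.
- Alcohol ⇐ alkyne zipper ⇐ 1-octyne + (S)-1,2-epoxypentane (hydrolytic kinetic resolution); acid ⇐ methyl orsellinate by O-methylation, lateral lithiation/decylation and saponification.
- Ring order: ring A is bought, ring B is formed last but one (step 10). Ring A is carried as methyl ethers so that one BBr3 step unmasks all five phenols.

Key step: step 10

Assumption: the (S,S)-cobalt salen complex is taken to hydrate (R)-1,2-epoxypentane faster and leave the (S)-epoxide; if the sense is opposite for this substrate, the (R,R)-complex is used instead.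

**Route**

Step 1
Reactants: 1 racemic 1,2-epoxypentane
Product: 2 (S)-1,2-epoxypentane
Conditions: (S,S)-(salen)Co(OAc) (0.5 mol %; salen = N,N'-bis(3,5-di-tert-butylsalicylidene)cyclohexane-1,2-diaminate, trivalent cobalt), H2O (0.55 equiv), neat, 0 °C to rt; distillation
Reagents that add atoms: none
Why: Jacobsen hydrolytic kinetic resolution, in which the chiral cobalt complex hydrates the (R)-epoxide much faster, so the unreacted (S)-epoxide carrying the only stereocenter of the route should be recovered in high enantiomeric purity by distillation from the diol.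

Step 2
Reactants: 3 1-octyne; 2 (S)-1,2-epoxypentane
Product: 5 (S)-tridec-6-yn-4-ol, via lithium oct-1-yn-1-ide 4 (not isolated)
Conditions: n-BuLi, THF, −78 to 0 °C; then 2, DMPU, 0 °C to rt; H2O
Reagents that add atoms: none
Why: SN2 opening of the monosubstituted epoxide by the lithium acetylide at the unhindered CH2 terminus, so the carbinol carbon is not touched and stays (S).

Step 3
Reactants: 5 (S)-tridec-6-yn-4-ol
Product: 6 (S)-tridec-12-yn-4-ol
Conditions: KH, H2N(CH2)3NH2, 0 °C to rt; H2O
Reagents that add atoms: none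
Why: Alkyne zipper isomerization with potassium 3-aminopropylamide, in which the triple bond migrates through allene/alkyne equilibria away from the alkoxide-bearing carbon (which blocks the other direction) and is trapped at the chain end as the terminal acetylide, the alkoxide carbon not being deprotonated so that C4 should be retained.

Step 4
Reactants: 7 methyl 2,4-dihydroxy-6-methylbenzoate (methyl orsellinate)
Product: 8 methyl 2,4-dimethoxy-6-methylbenzoate
Conditions: MeI (excess), K2CO3, acetone, reflux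
Reagents that add atoms: iodomethane, CI
Why: Williamson O-methylation of both phenols, the hydrogen-bonded ortho-hydroxyl needing excess reagent and heat.

Step 5
Reactants: 8 methyl 2,4-dimethoxy-6-methylbenzoate; 9 1-iododecane
Product: 11 methyl 2,4-dimethoxy-6-undecylbenzoate, via benzylic lithium toluate 10 (not isolated)
Conditions: LiN(i-Pr)2 (LDA), THF, −78 °C; then 9, −78 to 0 °C
Reagents that add atoms: none
Why: Lateral (benzylic) lithiation of the ortho-toluate gives the ester-stabilised benzylic anion, which is alkylated by the primary iodide in an SN2 reaction and so turns the C6 methyl into undecyl.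

Step 6
Reactants: 11 methyl 2,4-dimethoxy-6-undecylbenzoate
Product: 12 2,4-dimethoxy-6-undecylbenzoic acid
Conditions: KOH, DMSO/H2O, 100 °C; then cold 1 M HCl
Reagents that add atoms: potassium hydroxide, [K+].[OH-]
Why: Saponification of the hindered 2,6-disubstituted benzoate by poorly solvated hydroxide in hot aqueous DMSO, the aryl methyl ethers and the alkyl chain being inert and cold acidification avoiding protodecarboxylation.

Step 7
Reactants: 6 (S)-tridec-12-yn-4-ol; 12 2,4-dimethoxy-6-undecylbenzoic acid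
Product: 14 (R)-tridec-12-yn-4-yl 2,4-dimethoxy-6-undecylbenzoate, via alkoxyphosphonium carboxylate 13 (not isolated)
Conditions: PPh3, DIAD, THF, 0 °C to rt
Reagents that add atoms: none
Why: Mitsunobu esterification, in which the carboxylate displaces the phosphonium-activated oxygen at C4 in an SN2 step, which avoids attack at the hindered acyl carbon and inverts C4 from (S) to the (R) configuration of the target.

Step 8
Reactants: 14 (R)-tridec-12-yn-4-yl 2,4-dimethoxy-6-undecylbenzoate
Product: 15 (R)-11-(4,4-dichloro-3-oxocyclobut-1-en-1-yl)undecan-4-yl 2,4-dimethoxy-6-undecylbenzoate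
Conditions: Cl3CCOCl, Zn–Cu couple, Et2O/DME, rt
Reagents that add atoms: trichloroacetyl chloride, ClC(=O)C(Cl)(Cl)Cl
Why: [2+2] cycloaddition of dichloroketene (from zinc dechlorination of trichloroacetyl chloride) with the terminal alkyne, the nucleophilic terminal CH bonding to the ketene carbonyl carbon so that the chain sits on C3 of the cyclobutenone.

Step 9
Reactants: 15 (R)-11-(4,4-dichloro-3-oxocyclobut-1-en-1-yl)undecan-4-yl 2,4-dimethoxy-6-undecylbenzoate
Product: 16 (R)-11-(3-oxocyclobut-1-en-1-yl)undecan-4-yl 2,4-dimethoxy-6-undecylbenzoate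
Conditions: Zn dust, AcOH, TMEDA, EtOH, 0 °C to rt
Reagents that add atoms: none
Why: Reductive dechlorination of the alpha,alpha-dichloroketone with zinc under amine-buffered acetic acid conditions, which should remove both chlorines without opening the strained enone and leaves ester and ethers untouched.

Step 10
Reactants: 16 (R)-11-(3-oxocyclobut-1-en-1-yl)undecan-4-yl 2,4-dimethoxy-6-undecylbenzoate; 17 ethoxyacetylene
Product: 22 (R)-11-(3-ethoxy-5-hydroxyphenyl)undecan-4-yl 2,4-dimethoxy-6-undecylbenzoate, via vinylketene 18 (not isolated), via 4-alkenylcyclobutenone 19 (not isolated), via dienylketene 20 (not isolated), via cyclohexadienone 21 (not isolated)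
Conditions: 17 (3 equiv), toluene, 80 °C, sealed tube
Reagents that add atoms: none
Why: Danheiser benzannulation: thermal 4-pi electrocyclic opening of 16 gives vinylketene 18, whose ketene C=C adds the ynol ether in a [2+2] cycloaddition to 4-alkenylcyclobutenone 19, a second 4-pi opening gives dienylketene 20, and tautomerization of the cyclized dienone 21 gives the phenol. The closest known reaction type is this same annulation of 3-alkylcyclobutenones with alkoxyacetylenes to 5-alkylresorcinol monoethers. Ring B is closed by a thermal 6-pi electrocyclization of 20 that joins the ketene carbon to the terminal methylene carbon, giving the six-membered carbocycle. No stereocenter is created, and C4 of the chain, remote and without an acidic hydrogen, is not affected under neutral thermal conditions. The selectivity needed is the regiochemistry of the [2+2] step, secured by the polarization of ethoxyacetylene: its electron-rich CH terminus bonds to the electrophilic ketene carbonyl carbon, so ethoxy ends up meta to the new hydroxyl and the chain meta to both. No reagent other than heat is present, so the ester, the aryl methyl ethers and the alkyl chains are spectators.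

Step 11
Reactants: 22 (R)-11-(3-ethoxy-5-hydroxyphenyl)undecan-4-yl 2,4-dimethoxy-6-undecylbenzoate
Product: 23 (R)-11-(3,5-dihydroxyphenyl)undecan-4-yl 2,4-dihydroxy-6-undecylbenzoate
Conditions: BBr3 (8 equiv), CH2Cl2, −78 °C to rt; ice water
Reagents that add atoms: none
Why: Lewis-acid dealkylation of aryl alkyl ethers, in which bromide attacks the methyl or ethyl carbon of each boron-complexed ether (SN2) and releases the phenols on hydrolysis, while the secondary-alkyl 2,6-disubstituted benzoate, an ester class known to tolerate this reagent, should survive at or below room temperature with C4 unchanged.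

**Compound list**

1 | racemic 1,2-epoxypentane | CCCC1CO1 | starting material
2 | (S)-1,2-epoxypentane | CCC[C@H]1CO1 | intermediate
3 | 1-octyne | CCCCCCC#C | starting material
4 | lithium oct-1-yn-1-ide | [Li]C#CCCCCCC | intermediate
5 | (S)-tridec-6-yn-4-ol | CCC[C@H](O)CC#CCCCCCC | intermediate
6 | (S)-tridec-12-yn-4-ol | CCC[C@H](O)CCCCCCCC#C | intermediate
7 | methyl 2,4-dihydroxy-6-methylbenzoate | COC(=O)c1c(C)cc(O)cc1O | starting material
8 | methyl 2,4-dimethoxy-6-methylbenzoate | COC(=O)c1c(C)cc(OC)cc1OC | intermediate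
9 | 1-iododecane | CCCCCCCCCCI | starting material
10 | [3,5-dimethoxy-2-(methoxycarbonyl)phenyl]methyllithium | COC(=O)c1c(C[Li])cc(OC)cc1OC | intermediate
11 | methyl 2,4-dimethoxy-6-undecylbenzoate | CCCCCCCCCCCc1cc(OC)cc(OC)c1C(=O)OC | intermediate
12 | 2,4-dimethoxy-6-undecylbenzoic acid | CCCCCCCCCCCc1cc(OC)cc(OC)c1C(=O)O | intermediate
13 | triphenyl{[(4S)-tridec-12-yn-4-yl]oxy}phosphonium 2,4-dimethoxy-6-undecylbenzoate | CCC[C@H](O[P+](c1ccccc1)(c1ccccc1)c1ccccc1)CCCCCCCC#C.CCCCCCCCCCCc1cc(OC)cc(OC)c1C(=O)[O-] | intermediate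
14 | (R)-tridec-12-yn-4-yl 2,4-dimethoxy-6-undecylbenzoate | CCCCCCCCCCCc1cc(OC)cc(OC)c1C(=O)O[C@H](CCC)CCCCCCCC#C | intermediate
15 | (R)-11-(4,4-dichloro-3-oxocyclobut-1-en-1-yl)undecan-4-yl 2,4-dimethoxy-6-undecylbenzoate | CCCCCCCCCCCc1cc(OC)cc(OC)c1C(=O)O[C@H](CCC)CCCCCCCC1=CC(=O)C1(Cl)Cl | intermediate
16 | (R)-11-(3-oxocyclobut-1-en-1-yl)undecan-4-yl 2,4-dimethoxy-6-undecylbenzoate | CCCCCCCCCCCc1cc(OC)cc(OC)c1C(=O)O[C@H](CCC)CCCCCCCC1=CC(=O)C1 | intermediate
17 | ethoxyacetylene | CCOC#C | starting material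
18 | (R)-12-methylidene-14-oxotetradec-13-en-4-yl 2,4-dimethoxy-6-undecylbenzoate (vinylketene) | CCCCCCCCCCCc1cc(OC)cc(OC)c1C(=O)O[C@H](CCC)CCCCCCCC(=C)C=C=O | intermediate
19 | (4R)-12-(2-ethoxy-4-oxocyclobut-2-en-1-yl)tridec-12-en-4-yl 2,4-dimethoxy-6-undecylbenzoate (both epimers at the ring carbon) | CCCCCCCCCCCc1cc(OC)cc(OC)c1C(=O)O[C@H](CCC)CCCCCCCC(=C)C1C(=O)C=C1OCC | intermediate
20 | (4R,13E)-14-ethoxy-12-methylidene-16-oxohexadeca-13,15-dien-4-yl 2,4-dimethoxy-6-undecylbenzoate (dienylketene) | CCCCCCCCCCCc1cc(OC)cc(OC)c1C(=O)O[C@H](CCC)CCCCCCCC(=C)/C=C(OCC)\C=C=O | intermediate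
21 | (R)-11-(3-ethoxy-5-oxocyclohexa-1,3-dien-1-yl)undecan-4-yl 2,4-dimethoxy-6-undecylbenzoate | CCCCCCCCCCCc1cc(OC)cc(OC)c1C(=O)O[C@H](CCC)CCCCCCCC1=CC(OCC)=CC(=O)C1 | intermediate
22 | (R)-11-(3-ethoxy-5-hydroxyphenyl)undecan-4-yl 2,4-dimethoxy-6-undecylbenzoate | CCCCCCCCCCCc1cc(OC)cc(OC)c1C(=O)O[C@H](CCC)CCCCCCCc1cc(O)cc(OCC)c1 | intermediate
23 | (R)-11-(3,5-dihydroxyphenyl)undecan-4-yl 2,4-dihydroxy-6-undecylbenzoate | CCCCCCCCCCCc1cc(O)cc(O)c1C(=O)O[C@H](CCC)CCCCCCCc1cc(O)cc(O)c1 | target

**Step count**

Total: 11 steps. Longest linear sequence: 8 steps (steps 1, 2, 3, 7, 8, 9, 10, 11; the acid branch through steps 4, 5, 6 is equally long).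

**Steps most likely to fail**

Step 10. The vinylketene may be consumed by O-acylation of the phenol already formed or by dimerization. The alkoxyalkyne may also decompose thermally before it is captured, or the cascade may stall before the 6-pi closure. The fallback builds ring B by cross-coupling instead; it sets out from 2 and 7 and comes back at 23. Epoxide 2 is opened with lithiated 1-hexyne (conditions of step 2) to give (S)-undec-6-yn-4-ol F1. The zipper conditions of step 3 give (S)-undec-10-yn-4-ol F2. Sonogashira coupling with commercial 1,3-bis(benzyloxy)-5-bromobenzene (PdCl2(PPh3)2, CuI, Et3N, DMF, 70 °C) gives (S)-11-[3,5-bis(benzyloxy)phenyl]undec-10-yn-4-ol F3. In parallel 7 is benzylated (BnBr, K2CO3, acetone) to methyl 2,4-bis(benzyloxy)-6-methylbenzoate F4, which is alkylated with 9 as in step 5 to methyl 2,4-bis(benzyloxy)-6-undecylbenzoate F5 and saponified as in step 6 to 2,4-bis(benzyloxy)-6-undecylbenzoic acid F6. Mitsunobu coupling of F3 with F6 gives (R)-11-[3,5-bis(benzyloxy)phenyl]undec-10-yn-4-yl 2,4-bis(benzyloxy)-6-undecylbenzoate F7. Hydrogenation over Pd/C (H2, EtOAc/EtOH) saturates the alkyne and removes the four benzyl groups to give 23.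

Step 11. Removal of the ethyl group may be slow, and the prolonged Lewis-acid exposure this requires may cause alkyl–oxygen fission of the secondary ester. The fallback de-ethylates before the ester exists and finishes by hydrogenolysis; it sets out from 6 and comes back at 23. Alcohol 6 is acetylated (Ac2O, pyridine) to (S)-tridec-12-yn-4-yl acetate F8. The conditions of steps 8 and 9 give (S)-11-(4,4-dichloro-3-oxocyclobut-1-en-1-yl)undecan-4-yl acetate F9 and then (S)-11-(3-oxocyclobut-1-en-1-yl)undecan-4-yl acetate F10. Benzannulation with 17 as in step 10 gives (S)-11-(3-ethoxy-5-hydroxyphenyl)undecan-4-yl acetate F11. Methanolysis (K2CO3, MeOH) gives (S)-3-ethoxy-5-(8-hydroxyundecyl)phenol F12. BBr3 in CH2Cl2 then cleaves the ethyl ether, the carbinol being held as its borate, to give (S)-5-(8-hydroxyundecyl)benzene-1,3-diol F13. Selective phenol benzylation (BnBr, K2CO3, acetone) gives (S)-11-[3,5-bis(benzyloxy)phenyl]undecan-4-ol F14. Mitsunobu coupling with acid F6, made as in the fallback for step 10, gives (R)-11-[3,5-bis(benzyloxy)phenyl]undecan-4-yl 2,4-bis(benzyloxy)-6-undecylbenzoate F15. Hydrogenolysis over Pd/C gives 23.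

Step 8. Cycloaddition to the unactivated alkyne may be slow, so that the ketene is lost to oligomerization and the zinc chloride formed attacks the electron-rich ring A. The fallback uses a keteniminium [2+2] cycloaddition instead; it sets out from 14 and comes back at 16, so that step 9 is not needed. N,N-dimethylacetamide, Tf2O and 2,4,6-collidine in refluxing 1,2-dichloroethane generate the keteniminium ion, which adds to the alkyne with the same regiochemistry to give N-{3-[(8R)-8-(2,4-dimethoxy-6-undecylbenzoyloxy)undecyl]cyclobut-2-en-1-ylidene}-N-methylmethanaminium trifluoromethanesulfonate F16. Hydrolysis with aqueous NaHCO3 gives 16.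

**Further compounds**

F1 | step 10 | (S)-undec-6-yn-4-ol | CCC[C@H](O)CC#CCCCC
F2 | step 10 | (S)-undec-10-yn-4-ol | CCC[C@H](O)CCCCCC#C
F3 | step 10 | (S)-11-[3,5-bis(benzyloxy)phenyl]undec-10-yn-4-ol | CCC[C@H](O)CCCCCC#Cc1cc(OCc2ccccc2)cc(OCc2ccccc2)c1
F4 | step 10 | methyl 2,4-bis(benzyloxy)-6-methylbenzoate | COC(=O)c1c(C)cc(OCc2ccccc2)cc1OCc1ccccc1
F5 | step 10 | methyl 2,4-bis(benzyloxy)-6-undecylbenzoate | CCCCCCCCCCCc1cc(OCc2ccccc2)cc(OCc2ccccc2)c1C(=O)OC
F6 | step 10 | 2,4-bis(benzyloxy)-6-undecylbenzoic acid | CCCCCCCCCCCc1cc(OCc2ccccc2)cc(OCc2ccccc2)c1C(=O)O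
F7 | step 10 | (R)-11-[3,5-bis(benzyloxy)phenyl]undec-10-yn-4-yl 2,4-bis(benzyloxy)-6-undecylbenzoate | CCCCCCCCCCCc1cc(OCc2ccccc2)cc(OCc2ccccc2)c1C(=O)O[C@H](CCC)CCCCCC#Cc1cc(OCc2ccccc2)cc(OCc2ccccc2)c1
F8 | step 11 | (S)-tridec-12-yn-4-yl acetate | CCC[C@H](OC(C)=O)CCCCCCCC#C
F9 | step 11 | (S)-11-(4,4-dichloro-3-oxocyclobut-1-en-1-yl)undecan-4-yl acetate | CCC[C@H](OC(C)=O)CCCCCCCC1=CC(=O)C1(Cl)Cl
F10 | step 11 | (S)-11-(3-oxocyclobut-1-en-1-yl)undecan-4-yl acetate | CCC[C@H](OC(C)=O)CCCCCCCC1=CC(=O)C1
F11 | step 11 | (S)-11-(3-ethoxy-5-hydroxyphenyl)undecan-4-yl acetate | CCC[C@H](OC(C)=O)CCCCCCCc1cc(O)cc(OCC)c1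
F12 | step 11 | (S)-3-ethoxy-5-(8-hydroxyundecyl)phenol | CCC[C@H](O)CCCCCCCc1cc(O)cc(OCC)c1
F13 | step 11 | (S)-5-(8-hydroxyundecyl)benzene-1,3-diol | CCC[C@H](O)CCCCCCCc1cc(O)cc(O)c1
F14 | step 11 | (S)-11-[3,5-bis(benzyloxy)phenyl]undecan-4-ol | CCC[C@H](O)CCCCCCCc1cc(OCc2ccccc2)cc(OCc2ccccc2)c1
F15 | step 11 | (R)-11-[3,5-bis(benzyloxy)phenyl]undecan-4-yl 2,4-bis(benzyloxy)-6-undecylbenzoate | CCCCCCCCCCCc1cc(OCc2ccccc2)cc(OCc2ccccc2)c1C(=O)O[C@H](CCC)CCCCCCCc1cc(OCc2ccccc2)cc(OCc2ccccc2)c1
F16 | step 8 | N-{3-[(8R)-8-(2,4-dimethoxy-6-undecylbenzoyloxy)undecyl]cyclobut-2-en-1-ylidene}-N-methylmethanaminium trifluoromethanesulfonate | CCCCCCCCCCCc1cc(OC)cc(OC)c1C(=O)O[C@H](CCC)CCCCCCCC1=CC(=[N+](C)C)C1.[O-]S(=O)(=O)C(F)(F)F
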